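Late in a flask like these I looked first at the reagent: its charge of 0.592 M is smaller than the 0.74 M of starting material, so it is the limiting reagent, and target stays under 80.0 % of the starting material charged. What I needed to know was how much of the reagent each flask uses in the time given.

common to all: starting material 0.74 M; reagent 0.592 M; second substrate 0.740 M; precatalyst 110 mM; time 3.0 d

|  | remark | temperature |
|---|---|---|
| amber | at 55 °C until 2.0 d, from then on at 70 °C |  |
| red |  | 70 °C |
| violet |  | 55 °C |

* the flask with the highest amount of target, in percent of the starting material charged ("all alike" if they lie within 1.5 percentage points) (amber / red / violet / all alike)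
* final target, as a percentage of the starting material charged, in amber
* final target, as a percentage of the starting material charged, in red
* final target, as a percentage of the starting material charged, in violet

- where a step has two of a species, its rate is k times that concentration squared, and two are used at each turn
- at 70 °C the constants are as listed, elsewhere as the activation energies make them

    starting material + reagent + catalyst → catalyst + target (k1 = 0.575 L² mol⁻² h⁻¹, Ea1 = 78.0 kJ mol⁻¹)
    second substrate + reagent + catalyst → catalyst + second product (k2 = 0.319 L² mol⁻² h⁻¹, Ea2 = 57.0 kJ mol⁻¹)
    starting material + reagent → uncatalysed product (k3 = 0.00141 L mol⁻¹ h⁻¹, Ea3 = 89.0 kJ mol⁻¹)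
    2 reagent → homo dimer (k4 = 0.0106 L mol⁻¹ h⁻¹, Ea4 = 74.0 kJ mol⁻¹)
    precatalyst → catalyst (k5 = 0.0183 h⁻¹, Ea5 = 107 kJ mol⁻¹)
    (constants at 70 °C)

I reckoned that with two times. The first is the precatalyst's time of becoming catalyst, 54.6 h at 70 °C. The second is the reagent's lifetime at the same temperature if the whole catalyst charge were working on both substrates at their charged amounts:

13.7 h

The first is 3.99 times the second, so at 70 °C the release of catalyst is the slower of the two. The catalyst's late arrival therefore costs a lag, and I counted the reagent's lifetimes after it, holding both substrates at their charges and leaving the homo dimer and the uncatalysed product out: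

lifetimes = [time − tact·(1 − e^(−time/tact))] / tcat

reagent left = e^(−lifetimes)

Red passes 2.33 reagent lifetimes in 3.0 d. At 55 °C violet's two times become 303 h and 42.0 h, so violet passes 0.188 lifetimes, fewer than red. I expected more target in red than in violet, and I placed amber, cold until 2.0 d and hot afterwards, between them.

The forecast chose red, with 16.5 % in amber, 31 % in red and 6.2 % in violet. Of violet it said: “activation is slow, with catalyst only about 0.023 M”.

The run gave red: 31.0 % of target in red, 16.5 % in amber and 6.30 % in violet. Red's answer moves by 5 points at 0.462 M or 0.745 M of reagent, or at a time of 2.18 d. By the count, red's 2.33 lifetimes leave 9.73 % of the reagent, and red held 9.75 % at 3.00 d. For the red flask read early, at 30 h, the count gives 0.503 lifetimes and 60.5 % of the reagent, but that flask held 46 %, beside 0.0627 M of homo dimer.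

The rate constants were set for the occasion, and the outcome is calculated.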